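Assumption: the SMILES is read as achiral 2‑henicosyl‑5,7‑dihydroxy‑4H‑chromen‑4‑one (C30H48O4) with an unbranched 21‑carbon chain on C2, so no stereochemical control is needed.

## The problem

The target 17 is a γ‑pyranone (ring C: O1, C2, C3, C4, C4a, C8a) fused to a phloroglucinol‑type benzene (ring A: C4a, C5, C6, C7, C8, C8a), with an unbranched C21 chain on C2. It has no stereocenter and no strained ring, so the difficulty is constitutional: a 1,3,5‑trioxygenated benzene and a β‑functionalised C24 acyl unit can combine to the chromone, to the isomeric 4‑alkylcoumarin or to a 2‑alkylidenebenzofuran‑3‑one, and only the first is wanted. On ring A the ring oxygen O1 and the carbonyl carbon C4 must sit on the neighbouring carbons C8a and C4a, with oxygen on C5 (next to C4a) and on C7. The chain has an odd number of carbons, whereas cheap fatty feedstock is even‑numbered (C22), so the chain and C2 are best taken together from one C22 unit. The free 5‑ and 7‑hydroxyl groups are acidic and make ring A very electron‑rich, so they must be masked through every organometallic step and freed at the end without opening the pyranone, which hot hydroxide or amines attack at C2; the C22 to C32 intermediates are waxes that dissolve poorly in the cold. The feature that the plan exploits is the bond C4a–C8a together with its neighbour C5: C8a carries an atom that arrives as a nucleophile (O1), C4a an atom that arrives as an electrophile (C4), and C5 carries oxygen. This is exactly what remains when a nucleophile–electrophile pair adds across a 3‑alkoxybenzyne, whose alkoxy group sends the nucleophile to the far carbon. O1 and the C4=O group are together the three atoms of a carboxyl group, and because O1, O5 and O7 are 1,3,5‑related, ring A before annulation has a mirror plane that makes its two positions ortho to O1 equivalent.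

## Retrosynthesis

**17 to 16.** The two O–H bonds at C5 and C7 are traced back to O–CH3 bonds, giving dimethyl ether 16. Methyl ethers are chosen over benzyl or silyl groups because they are inert to n‑BuLi, to fluoride and to 125 °C, all of which the route needs, and because the matching phenol 6 is commercial. The forward reaction must cleave two aryl methyl ethers, one of them (C7) without help from the carbonyl group, and leave the pyranone intact.

**16 to 13 and 5 (key disconnection).** Both bonds that tie ring C to ring A are cut, C4–C4a and O1–C8a, together with O1–C2. Ring C disappears completely: ring A becomes 3,5‑dimethoxybenzyne 14, released from silyl triflate 13, and O1, C4(=O), C3, C2 and the chain become tetracos‑2‑ynoic acid 5. The neighbouring cuts (O1–C2 alone, or C4–C4a alone) each leave one aryl–ring C bond to be set up beforehand on a ring that already carries three oxygens. This cut needs no ortho hydroxy–acyl pair on the arene at all. The precursors are a monocyclic arene and a straight‑chain acid against a fully substituted bicycle. The forward reaction must put the carboxylate oxygen on the aryne carbon remote from the C3 methoxy group and the acyl carbon on the carbon next to it, then close ynone 15 in the 6‑endo mode.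

**5 to 3, 2 and 1.** The C1–C2 bond of the acid is cut to CO2 and acetylide 4, and the triple bond is traced to dibromoalkene 3 and aldehyde 2, which comes from docosan‑1‑ol 1. The aldehyde carbon of 2 becomes C2 of the chromone and its 21 other carbons become the chain, so the odd chain is drawn from even‑numbered feedstock. An alkylation route to 5 would need a C21 halide, which is far less accessible. The forward steps are a one‑carbon homologation and a carboxylation, each on an unfunctionalised chain.

**13 to 11, 7 and 6.** The O–S bond of the triflate is traced to carbamate 11, and the C2–Si bond to directed ortho‑metalation of carbamate 7, made from 3,5‑dimethoxyphenol 6. The mirror plane of 7 makes the two positions between the carbamate and a methoxy group identical, so the silyl group can only enter where the aryne needs it. Electrophilic halogenation of 6 would offer no such control between C2 and C4. The forward reactions must lithiate next to the strongest directing group and exchange the carbamate for triflate without losing the aryl–silicon bond.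

## Roads not taken

**Alternative 1:** the obvious route cuts O1–C2 and C2–C3 (Baker–Venkataraman). Commercial 2‑hydroxy‑4,6‑dimethoxyacetophenone is O‑acylated with docosanoyl chloride, base shifts the acyl group to carbon to give β‑diketone A1, and acid closes ring C at the heteroatom to give 16. It is no longer than the chosen plan. It is set aside for three reasons:
- Ring C is closed at oxygen on a ring A whose ortho hydroxy–acyl pattern has to be bought ready‑made.
- The acyl donor has an enolisable α‑CH2, so ester enolisation, ketene formation and retro‑Claisen cleavage of A1 compete with the acyl shift.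
- The sequence is linear and makes one ring bond per step, whereas the chosen plan joins two independent halves in the ring‑forming step.

**Alternative 2:** cut C4–C4a and C3–C4 with carbon monoxide as C4. The forward key step is a carbonylative Sonogashira coupling of 2‑iodo‑3,5‑dimethoxyphenol A2 with tricos‑1‑yne A3 (PdCl2(PPh3)2, CO, Et2NH), which passes through 15 to 16. Its weaknesses are:
- Nothing in the structure of 6 secures iodination at C2 over C4, which is para to the hydroxyl group and flanked by two methoxy groups.
- The electron‑rich aryl iodide with two ortho substituents inserts CO slowly, so direct coupling and closure to a benzofuran compete.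

In the chosen plan the same positions are fixed by symmetry (step 5) and by the methoxy group beside the aryne (step 7), with no transition metal and no CO.

**Alternative 3:** cut only C4–C4a, closing ring C at a carbon–carbon bond. Methyl tetracos‑2‑ynoate A4 (from 5) takes up phenol 6 by oxa‑Michael addition, hydrolysis gives aryloxy‑enoic acid A5, and P2O5/MeSO3H closes the ring by Friedel–Crafts acylation at one of the two equivalent ortho positions. Its weaknesses are:
- The phloroglucinol‑type ring is also a carbon nucleophile towards the ynoate.
- Strong acid can split the aryl enol ether of A5 back to phenol and β‑keto acid, which recombine in the Pechmann sense to coumarin A6.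
- Only the Z isomer of A5 can cyclise.
- Four operations from 5 are needed where the chosen plan needs one.

Key step: step 7

## Steps

Step 1
Reactants: 1 docosan-1-ol
Product: 2 docosanal
Conditions: TEMPO (10 mol %), PhI(OAc)2 (1.1 equiv), CH2Cl2, 30 °C
Reagents that add atoms: none
Why: Oxoammonium (TEMPO) oxidation of a primary alcohol with PhI(OAc)2 as terminal oxidant stops at the aldehyde in dry CH2Cl2; the saturated chain has no other reactive site.

Step 2
Reactants: 2 docosanal
Product: 3 1,1-dibromotricos-1-ene
Conditions: CBr4, PPh3, Zn dust, CH2Cl2, rt (ylide preformed); then 2, 0 °C → rt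
Reagents that add atoms: carbon tetrabromide, BrC(Br)(Br)Br
Why: First half of the Corey–Fuchs reaction: the ylide Ph3P=CBr2 undergoes a Wittig reaction with the unhindered aldehyde; the new double bond carries two identical bromines, so no geometry has to be controlled.

Step 3
Reactants: 3 1,1-dibromotricos-1-ene
Product: 5 tetracos-2-ynoic acid, via lithium tricos-1-yn-1-ide 4 (not isolated)
Conditions: n-BuLi (2.2 equiv), THF, −78 → 0 °C; CO2 (gas), −78 °C → rt; 1 M HCl
Reagents that add atoms: carbon dioxide, O=C=O
Why: Second half of the Corey–Fuchs reaction: bromine–lithium exchange, Fritsch–Buttenberg–Wiechell rearrangement and deprotonation should give acetylide 4, which is carboxylated by CO2; acidification frees the acid.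

Step 4
Reactants: 6 3,5-dimethoxyphenol
Product: 7 3,5-dimethoxyphenyl N-(propan-2-yl)carbamate
Conditions: i-PrNCO, Et3N (cat.), CH2Cl2, rt
Reagents that add atoms: isopropyl isocyanate (2-isocyanatopropane), CC(C)N=C=O
Why: Base‑catalysed addition of the phenol to the isocyanate gives the N‑monoalkyl carbamate, a strong ortho‑directing group that can still be removed under mild base.

Step 5
Reactants: 7 3,5-dimethoxyphenyl N-(propan-2-yl)carbamate
Product: 11 3,5-dimethoxy-2-(trimethylsilyl)phenyl N-(propan-2-yl)carbamate, via N-silyl carbamate 8 (not isolated), via aryllithium 9 (not isolated), via N-silyl C-silyl carbamate 10 (not isolated)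
Conditions: TBSOTf, TMEDA, Et2O, 0 °C → rt; n-BuLi, TMEDA, −78 °C; TMSCl, −78 °C → rt; cold aq. NaHSO4 (brief)
Reagents that add atoms: chlorotrimethylsilane, C[Si](C)(C)Cl
Why: Directed ortho‑metalation: after temporary N‑silylation (8) the carbamate directs n‑BuLi to a position between the carbamate oxygen and a methoxy group, and the two such positions are equivalent by the mirror plane of 7, while C4 between the two weaker methoxy directors should stay untouched; TMSCl traps aryllithium 9 and the N–Si bond of 10 is hydrolysed on work‑up.

Step 6
Reactants: 11 3,5-dimethoxy-2-(trimethylsilyl)phenyl N-(propan-2-yl)carbamate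
Product: 13 3,5-dimethoxy-2-(trimethylsilyl)phenyl trifluoromethanesulfonate, via silylphenol 12 (not isolated)
Conditions: DBU, Et2NH, MeCN, 40 °C; then PhNTf2, rt
Reagents that add atoms: N-phenylbis(trifluoromethanesulfonimide), O=S(=O)(N(c1ccccc1)S(=O)(=O)C(F)(F)F)C(F)(F)F
Why: E1cB cleavage of the N‑monoalkyl carbamate by DBU (the isocyanate released is trapped by Et2NH as a urea) gives the phenoxide of 12, which is triflated in the same flask; this is the standard carbamate route to ortho‑silylaryl triflates and stays basic throughout, which protects the aryl–silicon bond.

Step 7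
Reactants: 5 tetracos-2-ynoic acid; 13 3,5-dimethoxy-2-(trimethylsilyl)phenyl trifluoromethanesulfonate
Product: 16 2-henicosyl-5,7-dimethoxy-4H-chromen-4-one, via 3,5-dimethoxybenzyne 14 (not isolated), via ortho-hydroxyaryl ynone 15 (not isolated)
Conditions: 13 (1.5 equiv), CsF (4 equiv), THF, 125 °C, sealed tube
Reagents that add atoms: none
Why: Fluoride removes the trimethylsilyl group of 13 and triflate leaves, giving aryne 14, while acid 5 is present as its cesium carboxylate. The carboxylate oxygen adds to the aryne carbon remote from the C3 methoxy group (future C8a), because the methoxy group beside the triple bond distorts and polarises it so that the developing carbanion sits on the carbon next to the C–O bond (future C4a); the C5 methoxy group is remote and has only a weak influence. The aryl anion attacks the neighbouring ester carbonyl (4‑exo‑trig) and the benzoxetene alkoxide opens to the ortho‑acyl phenoxide of 15, a net insertion of the aryne into the C–O bond of the acid; this is the known fluoride‑mediated reaction of arynes with carboxylic acids, which gives ortho‑hydroxyaryl ketones and, with 3‑substituted propiolic acids, chromones. The phenoxide of 15 then closes ring C by 6‑endo‑dig oxa‑Michael addition to the ynone (bond O1–C2), so that C4–C4a, O1–C8a and O1–C2 are made in one flask and both oxygens of ring C come from the carboxyl group. No stereocenter is formed. Four selectivities are needed: the regiochemistry of addition to the aryne, secured by the C3 methoxy group; acyl transfer in place of protonation of the aryl anion (which would stop at the aryl ester), favoured by the high temperature, the aprotic medium and excess CsF; attack on the carbonyl carbon and not on the alkyne β‑carbon (which would lead to a coumarin), secured because the aryl ester prefers the Z conformation that holds the carbanion over C=O and away from the triple bond; and 6‑endo over 5‑exo closure, favoured by the Michael polarity of the ynone and the aprotic medium.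

Step 8
Reactants: 16 2-henicosyl-5,7-dimethoxy-4H-chromen-4-one
Product: 17 2-henicosyl-5,7-dihydroxy-4H-chromen-4-one
Conditions: BBr3 (excess), CH2Cl2, −78 °C → rt; MeOH, then H2O
Reagents that add atoms: none
Why: Lewis acid cleavage of aryl methyl ethers: the C5 methoxy group should go first with chelation to the C4 carbonyl, the C7 methoxy group with excess BBr3 at room temperature; the pyranone and the alkyl chain are inert to BBr3 and the work‑up is not basic.

## Compound list

1 | docosan-1-ol | CCCCCCCCCCCCCCCCCCCCCCO | starting material
2 | docosanal | CCCCCCCCCCCCCCCCCCCCCC=O | intermediate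
3 | 1,1-dibromotricos-1-ene | CCCCCCCCCCCCCCCCCCCCCC=C(Br)Br | intermediate
4 | lithium tricos-1-yn-1-ide | CCCCCCCCCCCCCCCCCCCCCC#C[Li] | intermediate
5 | tetracos-2-ynoic acid | CCCCCCCCCCCCCCCCCCCCCC#CC(=O)O | intermediate
6 | 3,5-dimethoxyphenol | COc1cc(O)cc(OC)c1 | starting material
7 | 3,5-dimethoxyphenyl N-(propan-2-yl)carbamate | COc1cc(OC)cc(OC(=O)NC(C)C)c1 | intermediate
8 | 3,5-dimethoxyphenyl N-[tert-butyl(dimethyl)silyl]-N-(propan-2-yl)carbamate | COc1cc(OC)cc(OC(=O)N(C(C)C)[Si](C)(C)C(C)(C)C)c1 | intermediate
9 | [2-({[tert-butyl(dimethyl)silyl](propan-2-yl)carbamoyl}oxy)-4,6-dimethoxyphenyl]lithium | COc1cc(OC)c([Li])c(OC(=O)N(C(C)C)[Si](C)(C)C(C)(C)C)c1 | intermediate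
10 | 3,5-dimethoxy-2-(trimethylsilyl)phenyl N-[tert-butyl(dimethyl)silyl]-N-(propan-2-yl)carbamate | COc1cc(OC)c([Si](C)(C)C)c(OC(=O)N(C(C)C)[Si](C)(C)C(C)(C)C)c1 | intermediate
11 | 3,5-dimethoxy-2-(trimethylsilyl)phenyl N-(propan-2-yl)carbamate | COc1cc(OC)c([Si](C)(C)C)c(OC(=O)NC(C)C)c1 | intermediate
12 | 3,5-dimethoxy-2-(trimethylsilyl)phenol (formed as its DBU salt) | COc1cc(O)c([Si](C)(C)C)c(OC)c1 | intermediate
13 | 3,5-dimethoxy-2-(trimethylsilyl)phenyl trifluoromethanesulfonate | COc1cc(OC)c([Si](C)(C)C)c(OS(=O)(=O)C(F)(F)F)c1 | intermediate
14 | 3,5-dimethoxybenzyne (1,2-didehydro-3,5-dimethoxybenzene) | COC1=CC#CC(OC)=C1 | intermediate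
15 | 1-(2-hydroxy-4,6-dimethoxyphenyl)tetracos-2-yn-1-one (formed as its cesium phenoxide) | CCCCCCCCCCCCCCCCCCCCCC#CC(=O)c1c(O)cc(OC)cc1OC | intermediate
16 | 2-henicosyl-5,7-dimethoxy-4H-chromen-4-one | CCCCCCCCCCCCCCCCCCCCCc1cc(=O)c2c(OC)cc(OC)cc2o1 | intermediate
17 | 2-henicosyl-5,7-dihydroxy-4H-chromen-4-one | CCCCCCCCCCCCCCCCCCCCCc1cc(=O)c2c(O)cc(O)cc2o1 | target

## Step count and risks

Total step count: 8. Longest linear sequence: 5 steps (1 → 2 → 3 → 5 → 16 → 17, or 6 → 7 → 11 → 13 → 16 → 17).

**Step 7 (key step).** The most likely failure is protonation of the aryl anion before acyl transfer, so that the reaction stops at the aryl ester. Loss of CO2 from the cesium alkynoate at 125 °C and partial 5‑exo closure of the phenoxide are further risks. The fallback sets out from dibromoalkene 3 and comes back to the route at 16, passing through 15. Acetylide 4 is made as in step 3 and, in place of CO2, is added to commercial 2‑hydroxy‑4,6‑dimethoxybenzaldehyde (deprotonated beforehand with NaH, THF) to give racemic 1‑(2‑hydroxy‑4,6‑dimethoxyphenyl)tetracos‑2‑yn‑1‑ol F1. MnO2 in CH2Cl2 oxidises this benzylic propargylic alcohol to ynone 15. Et2NH in EtOH then adds to the ynone to give (E)‑3‑(diethylamino)‑1‑(2‑hydroxy‑4,6‑dimethoxyphenyl)tetracos‑2‑en‑1‑one F2, which can close only in the six‑membered mode and loses diethylamine to give 16.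

**Step 5 (and the silyl group in step 6).** Three things may go wrong: migration of the carbamoyl group to carbon (anionic ortho‑Fries) if the lithiated species warms, competing lithiation at C4 between the methoxy groups, and protodesilylation of the very electron‑rich arylsilane during acidic work‑up or during the carbamate cleavage of step 6. The fallback sets out from 6, comes back at 13 and bypasses steps 4 to 6. Ortho‑bromination of 6 (NBS, catalytic i‑Pr2NH, CH2Cl2) gives 2‑bromo‑3,5‑dimethoxyphenol F3, whose ortho selectivity over C4 is the point to be checked. HMDS then gives (2‑bromo‑3,5‑dimethoxyphenoxy)trimethylsilane F4. n‑BuLi in THF at −100 °C effects bromine–lithium exchange to [2,4‑dimethoxy‑6‑(trimethylsilyloxy)phenyl]lithium F5, which undergoes 1,3 oxygen‑to‑carbon silyl migration (retro‑Brook) to the lithium salt of 12. Tf2O converts this to 13.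

**Step 3.** The waxy dibromoalkene may dissolve poorly in THF at −78 °C, leaving the exchange and rearrangement incomplete, and the acetylide may be quenched by a proton before carboxylation. The fallback sets out from 2 and comes back at 5. Seyferth–Gilbert homologation with dimethyl (1‑diazo‑2‑oxopropyl)phosphonate (K2CO3, MeOH/THF, rt) gives tricos‑1‑yne F6 without cryogenic organolithium chemistry. Deprotonation with EtMgBr in THF at 50 °C, where the alkyne is soluble, then CO2 and HCl, gives 5.

**Step 8.** The C7 methoxy group has no neighbouring carbonyl to assist cleavage and may survive, and forcing the Lewis acid risks damage to the electron‑rich ring. The fallback sets out from 16 and comes back at 17 in two stages with different mechanisms. BCl3 (CH2Cl2, −78 → 0 °C) removes only the chelated C5 methyl group to give 2‑henicosyl‑5‑hydroxy‑7‑methoxy‑4H‑chromen‑4‑one F7. NaSEt in DMF at 120 °C then removes the C7 methyl group by SN2 attack at carbon, and acidification gives 17.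

## Further compounds

F1 | step 7 | 1-(2-hydroxy-4,6-dimethoxyphenyl)tetracos-2-yn-1-ol (racemic) | CCCCCCCCCCCCCCCCCCCCCC#CC(O)c1c(O)cc(OC)cc1OC
F2 | step 7 | (E)-3-(diethylamino)-1-(2-hydroxy-4,6-dimethoxyphenyl)tetracos-2-en-1-one | CCCCCCCCCCCCCCCCCCCCC/C(N(CC)CC)=C\C(=O)c1c(O)cc(OC)cc1OC
F3 | step 5 | 2-bromo-3,5-dimethoxyphenol | COc1cc(O)c(Br)c(OC)c1
F4 | step 5 | (2-bromo-3,5-dimethoxyphenoxy)trimethylsilane | COc1cc(O[Si](C)(C)C)c(Br)c(OC)c1
F5 | step 5 | [2,4-dimethoxy-6-(trimethylsilyloxy)phenyl]lithium | COc1cc(O[Si](C)(C)C)c([Li])c(OC)c1
F6 | step 3 | tricos-1-yne | CCCCCCCCCCCCCCCCCCCCCC#C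
F7 | step 8 | 2-henicosyl-5-hydroxy-7-methoxy-4H-chromen-4-one | CCCCCCCCCCCCCCCCCCCCCc1cc(=O)c2c(O)cc(OC)cc2o1
A1 | alternative 1 | 1-(2-hydroxy-4,6-dimethoxyphenyl)tetracosane-1,3-dione | CCCCCCCCCCCCCCCCCCCCCC(=O)CC(=O)c1c(O)cc(OC)cc1OC
A2 | alternative 2 | 2-iodo-3,5-dimethoxyphenol | COc1cc(O)c(I)c(OC)c1
A3 | alternative 2 | tricos-1-yne | CCCCCCCCCCCCCCCCCCCCCC#C
A4 | alternative 3 | methyl tetracos-2-ynoate | CCCCCCCCCCCCCCCCCCCCCC#CC(=O)OC
A5 | alternative 3 | (Z)-3-(3,5-dimethoxyphenoxy)tetracos-2-enoic acid | CCCCCCCCCCCCCCCCCCCCC/C(Oc1cc(OC)cc(OC)c1)=C/C(=O)O
A6 | alternative 3 | 4-henicosyl-5,7-dimethoxy-2H-chromen-2-one | CCCCCCCCCCCCCCCCCCCCCc1cc(=O)oc2cc(OC)cc(OC)c12
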